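If each trapped intermediate uses up one capture agent, counting turnovers tells us where trapped intermediate stops in this flask before any integration does.

- theta: substrate 0.24 M; coupling partner 1 equiv; capture agent 0.072 M; the very flask that is asked about, followed so far
- flask: substrate 0.24 M; coupling partner 1.00 equiv; capture agent 0.0720 M; time 15 d

- theta (time / d: trapped intermediate / %, product / %): 0.625: 9, 5; 1.25: 11, 9; 1.67: 18, 8; 2.50: 25, 15; 3.00: 28, 16

(scatter of a reading: 2 percentage points)

1. share of trapped intermediate in trapped intermediate plus product at 6.0 h
2. share of trapped intermediate in trapped intermediate plus product at 50 h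
3. share of trapped intermediate in trapped intermediate plus product at 15 d
4. which of trapped intermediate and product there is more of at 15 d

- the analysis behind the earlier runs scatters by 2 percentage points, standard deviation
- a reading or a percentage of product counts all its forms, free or not

Our count starts from the ceiling C, the capture agent charged over the substrate charged, 30.0% of the substrate; capture agent is then the limiting reagent for trapped intermediate. At 3.00 d the reading of 28% stands at 0.933 of one turnover, and a straight line reaches C at 3.21 d.

But a straight line is the hopeful case. Suppose instead that each span of 3.00 d uses that same fraction of the agent still there: 15 d is 5.00 spans, which leaves <0.001% of the turnover undone. So we put trapped intermediate at C at 15 d, granting the one-to-one count, which the readings cannot prove.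

Product is the harder doubt. Its mean pace carried to 15 d gives 80.0%, more than the 70.0% of substrate beside C, so that line fails. The pooled share of the readings is 63.2%, with a scatter of 2 percentage points on each reading. We commit to the two stopping together, product near 17.5%, and so to that share at 50 h and 15 d, though this step is a guess. For 6.0 h, before the first reading, we have no ground.

The forecast gave 63% at 6.0 h, 63% at 50 h and 37% at 15 d, with product ahead at 15 d, and it held that “the split stays constant until the agent runs out”.

The flask gives 40.6% at 6.0 h, 65.5% at 50 h and 67.9% at 15 d, with trapped intermediate ahead at 15 d, 30.0% against 14.2% of product. Product is highest at 5.90 d and stands at 14.2% at 15 d. With capture agent at 0% of its charge, C over C plus that product gives 67.9%.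

    capture agent + intermediate C → trapped intermediate (k = 0.00110 M⁻¹ s⁻¹)
    substrate + coupling partner ⇌ intermediate B (K = 8.10 M⁻¹, k = 1.10 × 10⁻⁴ M⁻¹ s⁻¹)
    substrate → intermediate A (k = 1.70 × 10⁻⁵ s⁻¹)
    crystals ⇌ product, rate k4*(cs4 - [product]) while solid is left; crystals form when [product] > cs4 (solubility = 0.0950 M, k = 2.40 × 10⁻⁴ s⁻¹)
    intermediate B ⇌ product (K = 22.0, k = 3.30 × 10⁻⁶ s⁻¹)
    coupling partner + intermediate A ⇌ intermediate C (K = 5.80 M⁻¹, k = 3.70 × 10⁻⁵ M⁻¹ s⁻¹)

In the flask with 0.14 M of substrate, the same equivalents of coupling partner and the same 0.0720 M of capture agent, C becomes 51.4%. The computed flask holds 51.4% of trapped intermediate beside 10.0% of product, with capture agent at 0% of its charge, a share of 83.7%.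

Readings and results are calculated with made-up constants; scatter was added.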